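**Assumption:** atom labels C1–C15 follow germacranolide numbering (lactone O on C6, angelate on C8, C12 = lactone carbonyl, C13 = methylidene); the sense of induction of the chiral controller in step 5 is assigned by analogy, and the antipodal controller is used if a model reaction shows the opposite sense; step 6 is written for the ligand enantiomer that gives (R)-10, with the sense checked in a model reaction.

## Retrosynthetic overview

1. Ring B (ten-membered carbocycle) is closed last, at C1=C2, by ring-closing metathesis of seco-diene 19.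
2. The C8–O angelate bond is made by Mitsunobu esterification with inversion of the 8S carbinol 16; this C–O bond sets C8.
3. Ring A (γ-lactone) is formed first: the O–C12 bond arises by alkoxycarbonylation of allenol 8 with CO, and the derived allylcopper joins C7 to C8 of aldehyde 13.
4. Allenol 8 comes from pent-1-en-4-yn-3-ol (Z-iodide by carbomagnesiation, C3–O by Sharpless resolution, C6–O by asymmetric allenylation); aldehyde 13 comes from 3-methylbut-3-en-1-ol (C10–O by asymmetric epoxidation).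
5. Order of ring formation: ring A, then ring B.

## Route

Step 1
Reactants: 1 pent-1-en-4-yn-3-ol (racemic)
Product: 3 rac-(4Z)-5-iodo-4-methylpenta-1,4-dien-3-ol, via alkenylmagnesium chelate 2 (not isolated)
Conditions: MeMgBr (3 equiv), CuI (10 mol%), THF, −10 to 23 °C; then I2, −78 to 0 °C
Reagents that add atoms: methylmagnesium bromide (C[Mg]Br); iodine (II)
Why: Copper-catalysed anti-carbomagnesiation of the propargylic alkoxide (Duboudin reaction) puts Me on the internal carbon and Mg, then I, cis to the carbinol carbon through a five-membered chelate, which fixes the Z-trisubstituted C4=C5 olefin.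

Step 2
Reactants: 3 rac-(4Z)-5-iodo-4-methylpenta-1,4-dien-3-ol
Product: 4 (3R,4Z)-5-iodo-4-methylpenta-1,4-dien-3-ol
Conditions: Ti(OiPr)4 (1.0 equiv), D-(−)-diisopropyl tartrate (1.2 equiv), t-BuOOH (0.6 equiv), 4 Å MS, CH2Cl2, −20 °C
Reagents that add atoms: none
Why: Sharpless kinetic resolution: with the D-tartrate the S enantiomer is epoxidised at its vinyl group much faster (the Z-iodoalkene is inert), so the R alcohol (C3 of the target) is recovered in high ee at about 55% conversion.

Step 3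
Reactants: 4 (3R,4Z)-5-iodo-4-methylpenta-1,4-dien-3-ol
Product: 5 tert-butyl{[(3R,4Z)-5-iodo-4-methylpenta-1,4-dien-3-yl]oxy}dimethylsilane
Conditions: TBSCl, imidazole, DMF, 23 °C
Reagents that add atoms: tert-butyldimethylsilyl chloride (CC(C)(C)[Si](C)(C)Cl)
Why: Standard silylation; the ether keeps C3–OH out of the organolithium, copper and Mitsunobu steps.

Step 4
Reactants: 5 tert-butyl{[(3R,4Z)-5-iodo-4-methylpenta-1,4-dien-3-yl]oxy}dimethylsilane
Product: 7 (2Z,4R)-4-{[tert-butyl(dimethyl)silyl]oxy}-3-methylhexa-2,5-dienal, via alkenyllithium 6 (not isolated)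
Conditions: t-BuLi (2.1 equiv), Et2O, −78 °C; DMF, −78 °C; then H2O
Reagents that add atoms: N,N-dimethylformamide (CN(C)C=O)
Why: Iodine–lithium exchange with retention of olefin geometry and formylation give the Z-enal (the formyl carbon becomes C6); −78 °C suppresses 1,4-silyl migration.

Step 5
Reactants: 7 (2Z,4R)-4-{[tert-butyl(dimethyl)silyl]oxy}-3-methylhexa-2,5-dienal
Product: 8 (4S,5Z,7R)-7-{[tert-butyl(dimethyl)silyl]oxy}-6-methylnona-1,2,5,8-tetraen-4-ol
Conditions: (1S,2S)-N,N′-bis(4-methylbenzenesulfonyl)-1,2-diphenylethane-1,2-diamine, BBr3, CH2Cl2, 0 to 23 °C; tributyl(propa-1,2-dien-1-yl)stannane, 23 °C; then 7, −78 °C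
Reagents that add atoms: tributyl(propa-1,2-dien-1-yl)stannane (C=C=C[Sn](CCCC)(CCCC)CCCC)
Why: Corey asymmetric allenylation: the chiral B-propargyl diazaborolidine adds through its γ-carbon in a chair transition state to the aldehyde face chosen by the controller, giving the 2,3-allenol and setting the carbinol that becomes C6.

Step 6
Reactants: 9 3-methylbut-3-en-1-ol
Product: 10 2-[(2R)-2-methyloxiran-2-yl]ethan-1-ol
Conditions: Hf(OtBu)4 (2 mol%), C2-symmetric bis-hydroxamic acid ligand from trans-cyclohexane-1,2-diamine (2.2 mol%; the enantiomer that gives the (R)-epoxide), cumene hydroperoxide, DMPU, 4 Å MS, toluene, 0 °C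
Reagents that add atoms: cumene hydroperoxide (CC(C)(OO)c1ccccc1)
Why: Hydroxyl-directed asymmetric epoxidation of a homoallylic alcohol (Yamamoto epoxidation) forms the C10–O bond and sets the tertiary centre.

Step 7
Reactants: 10 2-[(2R)-2-methyloxiran-2-yl]ethan-1-ol
Product: 12 (3R)-3-methylpent-4-ene-1,3-diol, via sulfonium betaine 11 (not isolated)
Conditions: Me3S+ I− (4 equiv), n-BuLi (5 equiv), THF, −10 to 23 °C
Reagents that add atoms: trimethylsulfonium iodide (C[S+](C)C.[I-])
Why: Dimethylsulfonium methylide opens the epoxide at CH2 and the betaine loses Me2S (one-carbon homologation of an epoxide to an allylic alcohol), leaving the stereocentre untouched.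

Step 8
Reactants: 12 (3R)-3-methylpent-4-ene-1,3-diol
Product: 13 (3R)-3-hydroxy-3-methylpent-4-enal
Conditions: 2,2,6,6-tetramethylpiperidin-1-oxyl (10 mol%), PhI(OAc)2 (1.1 equiv), CH2Cl2, 23 °C; used crude
Reagents that add atoms: none
Why: Oxoammonium oxidation is selective for the primary alcohol and leaves the tertiary allylic alcohol alone.

Step 9
Reactants: 8 (4S,5Z,7R)-7-{[tert-butyl(dimethyl)silyl]oxy}-6-methylnona-1,2,5,8-tetraen-4-ol; 13 (3R)-3-hydroxy-3-methylpent-4-enal
Product: 16 (4R,5R)-5-[(1Z,3R)-3-{[tert-butyl(dimethyl)silyl]oxy}-2-methylpenta-1,4-dien-1-yl]-4-[(1S,3R)-1,3-dihydroxy-3-methylpent-4-en-1-yl]-3-methylideneoxolan-2-one, via alkoxycarbonylcopper 14 (not isolated), via allylcopper lactone 15 (not isolated)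
Conditions: CuCl (10 mol%), 1,3-bis(2,6-diisopropylphenyl)imidazolium chloride (10 mol%), NaOtBu (20 mol%), CO (5 atm), 13 (1.5 equiv), THF, 30 °C
Reagents that add atoms: carbon monoxide ([C-]#[O+])
Why: Proposed new method: the monovalent copper alkoxide of 8 inserts CO to give alkoxycarbonylcopper 14 (the lactone C–O bond), 5-exo syn-carbocupration of the distal allene π-bond closes ring A and gives allylcopper 15, which adds through C7 to aldehyde 13 in a chair transition state on the face anti to the C6 side chain (7R, and 8S from the anti preference of an E-type cyclic allylmetal), and the new copper alkoxide is protonated by 8 to turn the catalyst over; the closest known reactions are the carbonylation of CuOtBu to an alkoxycarbonylcopper, copper-catalysed borylative or reductive allene–aldehyde couplings through allylcopper species, and the PdCl2/CuCl2 chlorocyclocarbonylation of 2,3-allenols.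

Step 10
Reactants: 16 (the 8S alcohol from step 9); 17 (2Z)-2-methylbut-2-enoic acid (angelic acid)
Product: 18 (1R,3R)-1-[(2R,3R)-2-[(1Z,3R)-3-{[tert-butyl(dimethyl)silyl]oxy}-2-methylpenta-1,4-dien-1-yl]-4-methylidene-5-oxooxolan-3-yl]-3-hydroxy-3-methylpent-4-en-1-yl (2Z)-2-methylbut-2-enoate
Conditions: PPh3 (2.5 equiv), diisopropyl azodicarboxylate (2.5 equiv), 17 (2.5 equiv), toluene, 0 to 23 °C
Reagents that add atoms: none
Why: Mitsunobu esterification forms the C8–O bond by SN2 displacement of the oxyphosphonium with inversion (8S to 8R) under neutral conditions that keep the Z acid intact; the tertiary C10–OH does not react.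

Step 11
Reactants: 18 (the silyl-protected angelate from step 10)
Product: 19 (1R,3R)-3-hydroxy-1-[(2R,3R)-2-[(1Z,3R)-3-hydroxy-2-methylpenta-1,4-dien-1-yl]-4-methylidene-5-oxooxolan-3-yl]-3-methylpent-4-en-1-yl (2Z)-2-methylbut-2-enoate
Conditions: HF·pyridine, pyridine, THF, 0 to 23 °C
Reagents that add atoms: none
Why: Buffered fluoride desilylation frees C3–OH without touching the angelate, the tertiary allylic alcohol or the α-methylene lactone.

Step 12
Reactants: 19 (the seco-diene from step 11)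
Product: 20 (3aR,4R,6R,7E,9R,10Z,11aR)-6,9-dihydroxy-6,10-dimethyl-3-methylidene-2-oxo-2,3,3a,4,5,6,9,11a-octahydrocyclodeca[b]furan-4-yl (2Z)-2-methylbut-2-enoate (target)
Conditions: second-generation Grubbs catalyst (10 mol%), 1,4-benzoquinone (20 mol%), toluene (1 mM), 80 °C
Reagents that add atoms: none
Why: Ring-closing metathesis of the two monosubstituted allylic-alcohol olefins closes ring B at C1=C2; the E olefin is expected under reversible (thermodynamic) conditions, and the 1,1-disubstituted acrylate and the trisubstituted olefins are poor metathesis partners.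

## Compound list

1 | pent-1-en-4-yn-3-ol (racemic) | C=CC(O)C#C | starting material
2 | 5-ethenyl-4-methyl-2,5-dihydro-1,2-oxamagnesole (alkenylmagnesium chelate) | C=CC1O[Mg]C=C1C | intermediate
3 | rac-(4Z)-5-iodo-4-methylpenta-1,4-dien-3-ol | I/C=C(/C)C(O)C=C | intermediate
4 | (3R,4Z)-5-iodo-4-methylpenta-1,4-dien-3-ol | I/C=C(/C)[C@H](O)C=C | intermediate
5 | tert-butyl{[(3R,4Z)-5-iodo-4-methylpenta-1,4-dien-3-yl]oxy}dimethylsilane | I/C=C(/C)[C@H](O[Si](C)(C)C(C)(C)C)C=C | intermediate
6 | [(1Z,3R)-3-{[tert-butyl(dimethyl)silyl]oxy}-2-methylpenta-1,4-dien-1-yl]lithium | [Li]/C=C(/C)[C@H](O[Si](C)(C)C(C)(C)C)C=C | intermediate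
7 | (2Z,4R)-4-{[tert-butyl(dimethyl)silyl]oxy}-3-methylhexa-2,5-dienal | O=C/C=C(/C)[C@H](O[Si](C)(C)C(C)(C)C)C=C | intermediate
8 | (4S,5Z,7R)-7-{[tert-butyl(dimethyl)silyl]oxy}-6-methylnona-1,2,5,8-tetraen-4-ol | C=C=C[C@H](O)/C=C(/C)[C@H](O[Si](C)(C)C(C)(C)C)C=C | intermediate
9 | 3-methylbut-3-en-1-ol | C=C(C)CCO | starting material
10 | 2-[(2R)-2-methyloxiran-2-yl]ethan-1-ol | C[C@@]1(CCO)CO1 | intermediate
11 | lithium (3R)-5-(dimethylsulfaniumyl)-3-methyl-3-oxidopentan-1-olate (sulfonium betaine) | C[S+](C)CC[C@](C)([O-])CC[O-].[Li+] | intermediate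
12 | (3R)-3-methylpent-4-ene-1,3-diol | C=C[C@](C)(O)CCO | intermediate
13 | (3R)-3-hydroxy-3-methylpent-4-enal | C=C[C@](C)(O)CC=O | intermediate
14 | {[(4S,5Z,7R)-7-{[tert-butyl(dimethyl)silyl]oxy}-6-methylnona-1,2,5,8-tetraen-4-yl]oxycarbonyl}copper (carbene ligand omitted) | C=C=C[C@H](OC(=O)[Cu])/C=C(/C)[C@H](O[Si](C)(C)C(C)(C)C)C=C | intermediate
15 | {[(5R)-5-[(1Z,3R)-3-{[tert-butyl(dimethyl)silyl]oxy}-2-methylpenta-1,4-dien-1-yl]-2-oxo-2,5-dihydrofuran-3-yl]methyl}copper (carbene ligand omitted) | O=C1O[C@H](/C=C(/C)[C@H](O[Si](C)(C)C(C)(C)C)C=C)C=C1C[Cu] | intermediate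
16 | (4R,5R)-5-[(1Z,3R)-3-{[tert-butyl(dimethyl)silyl]oxy}-2-methylpenta-1,4-dien-1-yl]-4-[(1S,3R)-1,3-dihydroxy-3-methylpent-4-en-1-yl]-3-methylideneoxolan-2-one | C=C1C(=O)O[C@H](/C=C(/C)[C@H](O[Si](C)(C)C(C)(C)C)C=C)[C@H]1[C@@H](O)C[C@@](C)(O)C=C | intermediate
17 | (2Z)-2-methylbut-2-enoic acid (angelic acid) | C/C=C(/C)C(=O)O | starting material
18 | (1R,3R)-1-[(2R,3R)-2-[(1Z,3R)-3-{[tert-butyl(dimethyl)silyl]oxy}-2-methylpenta-1,4-dien-1-yl]-4-methylidene-5-oxooxolan-3-yl]-3-hydroxy-3-methylpent-4-en-1-yl (2Z)-2-methylbut-2-enoate | C=C1C(=O)O[C@H](/C=C(/C)[C@H](O[Si](C)(C)C(C)(C)C)C=C)[C@H]1[C@H](OC(=O)/C(C)=C\C)C[C@@](C)(O)C=C | intermediate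
19 | (1R,3R)-3-hydroxy-1-[(2R,3R)-2-[(1Z,3R)-3-hydroxy-2-methylpenta-1,4-dien-1-yl]-4-methylidene-5-oxooxolan-3-yl]-3-methylpent-4-en-1-yl (2Z)-2-methylbut-2-enoate | C=C1C(=O)O[C@H](/C=C(/C)[C@H](O)C=C)[C@H]1[C@H](OC(=O)/C(C)=C\C)C[C@@](C)(O)C=C | intermediate
20 | (3aR,4R,6R,7E,9R,10Z,11aR)-6,9-dihydroxy-6,10-dimethyl-3-methylidene-2-oxo-2,3,3a,4,5,6,9,11a-octahydrocyclodeca[b]furan-4-yl (2Z)-2-methylbut-2-enoate | C=C1C(=O)O[C@@H]2/C=C(/C)[C@H](O)/C=C/[C@](C)(O)C[C@@H](OC(=O)/C(C)=C\C)[C@@H]12 | target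

## Summary and fallbacks

Total steps: 12. Longest linear sequence: 9 (steps 1–5, then 9–12).

**Step 9 (proposed new method).** CO and allene insertion at copper may lose to protonation of allylcopper 15 or to base-induced dehydration of 13. The fallback uses known chemistry, sets out from 8 and returns at 16. Allenol 8 is treated with PdCl2 (5 mol%), CuCl2 (4 equiv) and CO (1 atm) in THF at 23 °C; this chlorocyclocarbonylation of a 2,3-allenol gives chloromethyl butenolide F1. Zinc dust and NaI in THF/aqueous NH4Cl at 0 °C then add F1 to aldehyde 13 (Barbier allylation of a 3-(halomethyl)butenolide, same chair transition state and facial bias) to give 16.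

**Step 10.** The C8 carbinol is hindered and angelic acid is a weak acid, so elimination toward C7 may compete with substitution. The fallback separates inversion from acylation, sets out from 16 and returns at 18. Mitsunobu reaction with formic acid (PPh3, diisopropyl azodicarboxylate, THF, 0 °C) gives the inverted formate F2. NaHCO3 in MeOH at 0 °C removes the formyl group to give the 8R alcohol F3. Yamaguchi esterification with 17 (2,4,6-trichlorobenzoyl chloride, Et3N, toluene; then F3, DMAP, 80 °C) acylates with retention and without Z/E isomerisation to give 18.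

**Step 12.** Ring strain, E/Z control and competing closure onto the C13 methylidene make the metathesis uncertain. The fallback closes ring B at C7–C8 instead, sets out from 8 and 12 and returns at 20. Chloromethyl butenolide F1 (made from 8 as above, no methylidene present) undergoes cross-metathesis with excess diol 12 (second-generation Grubbs catalyst, CH2Cl2, 40 °C) to give the E-configured diol F4. Oxidation with 2,2,6,6-tetramethylpiperidin-1-oxyl and PhI(OAc)2 gives aldehyde F5. Zinc dust and NaI in THF/aqueous NH4Cl at high dilution effect an intramolecular Barbier allylation that closes the ten-membered ring and creates the α-methylene lactone, giving macrocyclic alcohol F6. Mitsunobu esterification with 17 gives macrocyclic angelate silyl ether F7, and HF·pyridine then gives 20.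

Further compounds
F1 | step 9 | (5R)-5-[(1Z,3R)-3-{[tert-butyl(dimethyl)silyl]oxy}-2-methylpenta-1,4-dien-1-yl]-3-(chloromethyl)furan-2(5H)-one | O=C1O[C@H](/C=C(/C)[C@H](O[Si](C)(C)C(C)(C)C)C=C)C=C1CCl
F2 | step 10 | (1R,3R)-1-[(2R,3R)-2-[(1Z,3R)-3-{[tert-butyl(dimethyl)silyl]oxy}-2-methylpenta-1,4-dien-1-yl]-4-methylidene-5-oxooxolan-3-yl]-3-hydroxy-3-methylpent-4-en-1-yl formate | C=C1C(=O)O[C@H](/C=C(/C)[C@H](O[Si](C)(C)C(C)(C)C)C=C)[C@H]1[C@H](OC=O)C[C@@](C)(O)C=C
F3 | step 10 | (4R,5R)-5-[(1Z,3R)-3-{[tert-butyl(dimethyl)silyl]oxy}-2-methylpenta-1,4-dien-1-yl]-4-[(1R,3R)-1,3-dihydroxy-3-methylpent-4-en-1-yl]-3-methylideneoxolan-2-one | C=C1C(=O)O[C@H](/C=C(/C)[C@H](O[Si](C)(C)C(C)(C)C)C=C)[C@H]1[C@H](O)C[C@@](C)(O)C=C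
F4 | step 12 | (5R)-5-[(1Z,3R,4E,6R)-3-{[tert-butyl(dimethyl)silyl]oxy}-6,8-dihydroxy-2,6-dimethylocta-1,4-dien-1-yl]-3-(chloromethyl)furan-2(5H)-one | O=C1O[C@H](/C=C(/C)[C@H](O[Si](C)(C)C(C)(C)C)/C=C/[C@](C)(O)CCO)C=C1CCl
F5 | step 12 | (3R,4E,6R,7Z)-6-{[tert-butyl(dimethyl)silyl]oxy}-8-[(2R)-4-(chloromethyl)-5-oxo-2,5-dihydrofuran-2-yl]-3-hydroxy-3,7-dimethylocta-4,7-dienal | O=C1O[C@H](/C=C(/C)[C@H](O[Si](C)(C)C(C)(C)C)/C=C/[C@](C)(O)CC=O)C=C1CCl
F6 | step 12 | (3aR,4S,6R,7E,9R,10Z,11aR)-9-{[tert-butyl(dimethyl)silyl]oxy}-4,6-dihydroxy-6,10-dimethyl-3-methylidene-3a,4,5,6,9,11a-hexahydrocyclodeca[b]furan-2(3H)-one | C=C1C(=O)O[C@@H]2/C=C(/C)[C@H](O[Si](C)(C)C(C)(C)C)/C=C/[C@](C)(O)C[C@H](O)[C@@H]12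
F7 | step 12 | (3aR,4R,6R,7E,9R,10Z,11aR)-9-{[tert-butyl(dimethyl)silyl]oxy}-6-hydroxy-6,10-dimethyl-3-methylidene-2-oxo-2,3,3a,4,5,6,9,11a-octahydrocyclodeca[b]furan-4-yl (2Z)-2-methylbut-2-enoate | C=C1C(=O)O[C@@H]2/C=C(/C)[C@H](O[Si](C)(C)C(C)(C)C)/C=C/[C@](C)(O)C[C@@H](OC(=O)/C(C)=C\C)[C@@H]12
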